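Start from the late end of three earlier runs, where complex Q, with incoming ligand L and some leaving ligand J, has stood for 2.50 min. You are asked what holds most of the Q at 5.0 min in two new flasks, summer and dawn.

| setting | Friday's | Saturday's | Sunday's | summer | dawn |
|---|---|---|---|---|---|
| Q | 0.050 M | 0.050 M | 0.050 M | 0.050 M | 0.050 M |
| L | 2.5 equiv | 2.5 equiv | 2.5 equiv | 2.50 equiv | 2.50 equiv |
| J | 0.81 equiv | 0.99 equiv | 1.4 equiv | 1.00 equiv | 1.20 equiv |
| remark | run made earlier | run made earlier | run made earlier |  |  |
| time |  |  |  | 5.0 min | 5.0 min |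

| run | time / min | Q / % | E / % | Z / % | G / % |
|---|---|---|---|---|---|
| Friday's | 0.200 | 94 | 7 | 0 | 3 |
| Friday's | 0.667 | 74 | 17 | 1 | 6 |
| Friday's | 1.33 | 56 | 32 | 5 | 13 |
| Friday's | 2.00 | 38 | 38 | 0 | 16 |
| Friday's | 2.50 | 34 | 46 | 3 | 15 |
| Saturday's | 0.500 | 75 | 15 | 3 | 8 |
| Saturday's | 1.00 | 60 | 30 | 0 | 13 |
| Saturday's | 1.50 | 43 | 36 | 0 | 9 |
| Saturday's | 2.00 | 36 | 44 | 0 | 17 |
| Saturday's | 2.50 | 33 | 50 | 5 | 21 |
| Sunday's | 0.200 | 88 | 10 | 0 | 3 |
| Sunday's | 0.417 | 72 | 22 | 0 | 7 |
| Sunday's | 0.667 | 63 | 25 | 0 | 9 |
| Sunday's | 1.33 | 44 | 43 | 0 | 14 |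
| Sunday's | 2.50 | 22 | 62 | 1 | 15 |

(standard deviation of a reading: 2 percentage points)

- which of these there is most of at the end, counted by the Q in it, summer (E / Z / Q / G)
- which of these there is most of at the end, counted by the Q in it, dawn (E / Z / Q / G)
- amount of the one of these that there is most of at the end, in percent of the Q charged, summer
- amount of the one of these that there is most of at the end, in percent of the Q charged, dawn

- the analysis behind the earlier runs scatters by 2 percentage points, standard deviation

Here is the odd pair. Sunday's run, charged with 1.4 equiv of J, has 22 % of its Q left, less than the 34 % of Friday's run with 0.81 equiv, though you expect added leaving ligand to hold an exchange back. The readings clear this up: G reads 15 % on Sunday and 15 % on Friday, while E reads 62 % against 46 %. So I take J to attack Q and give E, in competition with L, which gives G and then Z.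

The last readings of Friday's, Saturday's and Sunday's runs give 7.89, 4.86 and 6.92 for E over G plus Z, times charged L over charged J. Their mean, 6.55, is my selectivity factor, the E made per G and Z made at equal J and L. All three runs carry the same L, so the L in it is assumed.

It gives 2.62 E per G and Z for summer and 3.15 for dawn. Saturday's run, nearest summer in J, keeps 33 % of its Q at 2.50 min. If the same fraction survives again by 5.0 min, summer keeps 10.9 %, and I expect E at 64.5 %.

The forecast says E in both flasks, 62 % for summer, below mine, and 67 % for dawn, on the ground that “E's rate scales with J”.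

The flasks give E at 64.1 % in summer and E at 69.6 % in dawn.

    J + Q → E (k = 0.140 /M/s)
    Z + L ⇌ J + X (K = 4.10, k = 0.0210 /M/s)
    G + L ⇌ J + Z (K = 0.100, k = 0.00870 /M/s)
    Q + L ⇌ J + G (K = 0.480, k = 0.0230 /M/s)

Read back, the factor is 7.30 in summer and 7.65 in dawn, inside the earlier spread. The gap between the flasks comes from the extra J: dawn at summer's J gives 64.1 % of E, not 69.6 %. The back reaction of J with G is not the reason for summer's E: with that step taken away, summer's E goes from 64.1 % to 62.3 %.

Now read dawn at 80 s: the carried factor gives 3.15 E per G and Z. That flask holds 40.6 % of E, 13.1 % of G and 0.543 % of Z, a ratio of 2.98, and Q leads at 45.7 %.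

The earlier runs and the new flask stem from a simulated flask with made-up constants, and the scatter is random.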